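## Retrosynthetic overview

1. Target 22 ⇐ spiro enone 17: the dibromomethyl carbinol comes from LiCHBr2 addition while the C1=C2 alkene is masked as a β-phenylselanyl ketone (to force equatorial attack), followed by selenoxide elimination and desilylation.
2. 17 ⇐ symmetric spiro[5.5]undeca-1,4-dien-3-one 12: a temporary ether bridge from the C9 hydroxyl to the cis enone arm (oxa-Michael), CuH reduction of the other arm and ring-opening turn the non-stereogenic spiro carbon into the (6S) centre.
3. 12 ⇐ para-substituted phenol 11 carrying a terminal alkyne: gold-catalysed dearomative 6-exo-dig spirocyclisation joins the arene ipso carbon to the internal alkyne carbon, closing ring A onto the existing six-membered carbocycle (ring B) and creating the spiro carbon and the exocyclic methylidene.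
4. Enabling feature: the spiro carbon C6 lies para to the oxygen-bearing C3 of ring B, so ring B is a masked 4-alkylphenol with a nucleophilic ipso carbon; at the dienone stage its two arms (C1=C2 and C4=C5) are identical, so the ring closure poses no facial problem.
5. 11 ⇐ aryl Grignard + 3-methylbut-2-enal (quaternary CMe2), organocatalytic α-bromination (C8) and Cornforth-controlled allenylboration (C9). Ring order: B (as arene), A (key step), temporary oxa-bridge (made and removed), then adjustment of ring B.

Key step: step 6

Locants: every spirocycle is numbered as spiro[5.5]undecane with ring B = C1–C5, spiro carbon C6, then ring A C7 (CMe2), C8 (CHBr), C9 (CH–O), C10 (CH2), C11 (C=CH2); this numbering is kept fixed throughout.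

Assumption: the (2R,5R) antipode of 2,5-diphenylpyrrolidine is taken to deliver the (S)-bromide in step 2; if the sense is the reverse, the (2S,5S) catalyst is used.

## Route

Step 1
Reactants: 1 (4-bromophenoxy)(tert-butyl)dimethylsilane; 2 3-methylbut-2-enal
Product: 5 3-[4-(tert-butyldimethylsilyloxy)phenyl]-3-methylbutanal, via aryl Grignard reagent 3 (not isolated), via trimethylsilyl enol ether 4 (not isolated)
Conditions: Mg, THF; then CuBr·SMe2 (5 mol %), TMSCl, DMPU, 2, THF, −78 °C; 1 M HCl work-up
Reagents that add atoms: none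
Why: Copper-catalysed, TMSCl-accelerated conjugate addition of the aryl Grignard reagent to the β,β-disubstituted enal should build the quaternary benzylic carbon, the silyl enol ether being hydrolysed on work-up; no stereocentre is formed.

Step 2
Reactants: 5 3-[4-(tert-butyldimethylsilyloxy)phenyl]-3-methylbutanal
Product: 6 (2S)-2-bromo-3-[4-(tert-butyldimethylsilyloxy)phenyl]-3-methylbutanal
Conditions: (2R,5R)-2,5-diphenylpyrrolidine (20 mol %), PhCO2H (20 mol %), H2O, 4,4-dibromo-2,6-di-tert-butylcyclohexa-2,5-dien-1-one, CH2Cl2–pentane, −40 °C; used crude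
Reagents that add atoms: 4,4-dibromo-2,6-di-tert-butylcyclohexa-2,5-dien-1-one, CC(C)(C)C1=CC(Br)(Br)C=C(C(C)(C)C)C1=O
Why: Enamine-catalysed electrophilic α-bromination of the aldehyde (organocatalytic α-halogenation) should set the bromine-bearing centre as (S) by catalyst control, the C2-symmetric amine shielding one enamine face, and the neopentyl-type α-position should resist racemisation.

Step 3
Reactants: 6 (2S)-2-bromo-3-[4-(tert-butyldimethylsilyloxy)phenyl]-3-methylbutanal; 7 allenylboronic acid pinacol ester
Product: 9 (4R,5S)-5-bromo-6-[4-(tert-butyldimethylsilyloxy)phenyl]-6-methylhept-1-yn-4-ol, via pinacol borate ester 8 (not isolated)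
Conditions: CH2Cl2, 0 °C to rt; aq NaHCO3 work-up
Reagents that add atoms: none
Why: Allenylboration through a closed six-membered SE2′ transition state should give the homopropargylic alcohol with the anti (4R,5S) bromohydrin relationship by Cornforth–Evans control (C–Br antiperiplanar to C=O, attack past hydrogen), the borate ester being hydrolysed on work-up.

Step 4
Reactants: 9 (4R,5S)-5-bromo-6-[4-(tert-butyldimethylsilyloxy)phenyl]-6-methylhept-1-yn-4-ol
Product: 10 tert-butyl{4-[(3S,4R)-3-bromo-4-(tert-butyldimethylsilyloxy)-2-methylhept-6-yn-2-yl]phenoxy}dimethylsilane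
Conditions: TBSOTf, 2,6-lutidine, CH2Cl2, −78 to 0 °C; aq NaHCO3 work-up
Reagents that add atoms: tert-butyldimethylsilyl trifluoromethanesulfonate, CC(C)(C)[Si](C)(C)OS(=O)(=O)C(F)(F)F
Why: Silylation with a silyl triflate and a non-nucleophilic base should block the hindered secondary hydroxyl, which would otherwise add to the gold-activated alkyne or close onto the bromide to an epoxide, without touching the stereocentres.

Step 5
Reactants: 10 tert-butyl{4-[(3S,4R)-3-bromo-4-(tert-butyldimethylsilyloxy)-2-methylhept-6-yn-2-yl]phenoxy}dimethylsilane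
Product: 11 4-[(3S,4R)-3-bromo-4-(tert-butyldimethylsilyloxy)-2-methylhept-6-yn-2-yl]phenol
Conditions: KHF2, MeOH, rt
Reagents that add atoms: none
Why: Bifluoride in methanol should cleave the phenolic silyl ether much faster than the hindered alkyl silyl ether (chemoselective desilylation) and keeps the medium slightly acidic, so that no phenoxide forms that could displace the neighbouring bromide through its ipso carbon.

Step 6
Reactants: 11 4-[(3S,4R)-3-bromo-4-(tert-butyldimethylsilyloxy)-2-methylhept-6-yn-2-yl]phenol
Product: 12 (8S,9R)-8-bromo-9-(tert-butyldimethylsilyloxy)-7,7-dimethyl-11-methylidenespiro[5.5]undeca-1,4-dien-3-one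
Conditions: (JohnPhos)Au(MeCN)SbF6 (5 mol %), CH2Cl2, rt
Reagents that add atoms: none
Why: Cationic gold(I) activates the terminal alkyne and the arene carbon para to the hydroxyl (the only nucleophilic ring position within reach) attacks its internal carbon anti to gold; loss of the phenolic proton gives the cyclohexa-2,5-dienone and protodeauration gives the exocyclic methylidene, so the step is an isomerisation. The closest known reaction type is the gold-catalysed ipso-Friedel–Crafts (dearomative) spirocyclisation of phenols and naphthols carrying a tethered terminal alkyne, a vinylogous Conia-ene process. Ring A closes in the 6-exo-dig mode, helped by the gem-dimethyl group, and the slim alkyne is what allows two adjacent quaternary carbons to be joined. No new stereocentre arises: in the dienone the spiro carbon carries two identical enone arms, so no facial selectivity is needed and the (8S,9R) centres are untouched. The selectivities required are exo (Markovnikov) over 7-endo attack, secured by the terminal alkyne; carbon attack over participation of the C9 oxygen, secured by its bulky silyl ether; and the absence of base, which keeps the phenol from displacing the neighbouring bromide by aryl participation.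

Step 7
Reactants: 12 (8S,9R)-8-bromo-9-(tert-butyldimethylsilyloxy)-7,7-dimethyl-11-methylidenespiro[5.5]undeca-1,4-dien-3-one
Product: 14 (1S,6S,8S,9R)-8-bromo-1,9-epoxy-7,7-dimethyl-11-methylidenespiro[5.5]undec-4-en-3-one (ether oxygen bridges C9 and C1), via hydroxy dienone 13 (not isolated)
Conditions: HF·pyridine, pyridine, THF, 0 °C to rt; then DBU (0.2 equiv), CH2Cl2, rt
Reagents that add atoms: none
Why: Non-basic desilylation frees the axial C9 hydroxyl, which can reach only the enone arm on its own face of ring A, so base-catalysed intramolecular oxa-Michael addition (six-membered ether, 2-oxabicyclo[2.2.2]octane) should make the spiro carbon a defined (6S) centre by substrate geometry; the C1 configuration is of no consequence.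

Step 8
Reactants: 14 (1S,6S,8S,9R)-8-bromo-1,9-epoxy-7,7-dimethyl-11-methylidenespiro[5.5]undec-4-en-3-one
Product: 15 (1S,6S,8S,9R)-8-bromo-1,9-epoxy-7,7-dimethyl-11-methylidenespiro[5.5]undecan-3-one
Conditions: [(Ph3P)CuH]6, H2O, benzene–THF, rt
Reagents that add atoms: none
Why: Stryker-type copper hydride conjugate reduction is selective for the remaining enone over the isolated 1,1-disubstituted alkene, the alkyl bromide and the ketone, so only the enone arm not held in the ether bridge should be saturated.

Step 9
Reactants: 15 (1S,6S,8S,9R)-8-bromo-1,9-epoxy-7,7-dimethyl-11-methylidenespiro[5.5]undecan-3-one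
Product: 17 (6S,8S,9R)-8-bromo-9-(tert-butyldimethylsilyloxy)-7,7-dimethyl-11-methylidenespiro[5.5]undec-1-en-3-one, via silyl enol ether 16 (not isolated)
Conditions: TBSOTf, Et3N, CH2Cl2, −20 °C to rt; aq NaHCO3 work-up, then brief 0.5 M HCl–THF
Reagents that add atoms: tert-butyldimethylsilyl trifluoromethanesulfonate, CC(C)(C)[Si](C)(C)OS(=O)(=O)C(F)(F)F
Why: Soft enolisation followed by silyl-triflate-assisted β-elimination of the bridging ether oxygen (retro-oxa-Michael, as in ring-openings of oxabicyclic ketones) should unveil the C1=C2 enone on the arm cis to the C9 oxygen and return that oxygen as its silyl ether, with the spiro configuration retained.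

Step 10
Reactants: 17 (6S,8S,9R)-8-bromo-9-(tert-butyldimethylsilyloxy)-7,7-dimethyl-11-methylidenespiro[5.5]undec-1-en-3-one
Product: 18 (1R,6S,8S,9R)-8-bromo-9-(tert-butyldimethylsilyloxy)-7,7-dimethyl-11-methylidene-1-(phenylselanyl)spiro[5.5]undecan-3-one
Conditions: PhSeH, Et3N (0.2 equiv), CH2Cl2, 0 °C to rt
Reagents that add atoms: benzeneselenol, [SeH]c1ccccc1
Why: Amine-catalysed conjugate addition of the selenol (seleno-Michael) should temporarily saturate the enone, the selanyl group entering axially on the ring-B face opposite to the axial C11, so that ring B becomes a chair cyclohexanone with its axial carbonyl face blocked; the C1 centre is destroyed again in step 12.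

Step 11
Reactants: 18 (1R,6S,8S,9R)-8-bromo-9-(tert-butyldimethylsilyloxy)-7,7-dimethyl-11-methylidene-1-(phenylselanyl)spiro[5.5]undecan-3-one
Product: 19 (1R,3R,6S,8S,9R)-8-bromo-9-(tert-butyldimethylsilyloxy)-3-(dibromomethyl)-7,7-dimethyl-11-methylidene-1-(phenylselanyl)spiro[5.5]undecan-3-ol
Conditions: CH2Br2 (excess), LDA, THF, −90 °C; then 18, −90 to −78 °C; AcOH–THF quench at −78 °C
Reagents that add atoms: dibromomethane, BrCBr
Why: 1,2-Addition of dibromomethyllithium (carbenoid from deprotonation of dibromomethane) to the chair ketone should occur by equatorial attack, because the axial face is screened by the axial phenylselanyl group and H-5ax, placing CHBr2 equatorial and cis to C11 with the hydroxyl axial, i.e. the (3R) carbinol, whereas direct addition to enone 17 would be expected to come axially and give the epimer.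

Step 12
Reactants: 19 (1R,3R,6S,8S,9R)-8-bromo-9-(tert-butyldimethylsilyloxy)-3-(dibromomethyl)-7,7-dimethyl-11-methylidene-1-(phenylselanyl)spiro[5.5]undecan-3-ol
Product: 21 (3R,6S,8S,9R)-8-bromo-9-(tert-butyldimethylsilyloxy)-3-(dibromomethyl)-7,7-dimethyl-11-methylidenespiro[5.5]undec-1-en-3-ol, via selenoxide 20 (not isolated)
Conditions: 30 % H2O2, pyridine, CH2Cl2, 0 °C to rt
Reagents that add atoms: none
Why: Oxidation to the selenoxide and spontaneous syn-elimination, which can only run towards C2 because C6 is quaternary, should regenerate the C1=C2 double bond without touching the methylidene group or the tertiary carbinol.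

Step 13
Reactants: 21 (3R,6S,8S,9R)-8-bromo-9-(tert-butyldimethylsilyloxy)-3-(dibromomethyl)-7,7-dimethyl-11-methylidenespiro[5.5]undec-1-en-3-ol
Product: 22 Mailiohydrin, (3R,6S,8S,9R)-8-bromo-3-(dibromomethyl)-7,7-dimethyl-11-methylidenespiro[5.5]undec-1-ene-3,9-diol
Conditions: HF·pyridine, pyridine, THF, 0 °C to rt
Reagents that add atoms: none
Why: Buffered, non-basic fluoride cleavage of the secondary silyl ether (a base would close the dibromomethyl carbinol to a bromo-epoxide) should release the target with all four stereocentres intact.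

## Compound list

1 | (4-bromophenoxy)(tert-butyl)dimethylsilane | CC(C)(C)[Si](C)(C)Oc1ccc(Br)cc1 | starting material
2 | 3-methylbut-2-enal | CC(C)=CC=O | starting material
3 | [4-(tert-butyldimethylsilyloxy)phenyl]magnesium bromide (not isolated) | CC(C)(C)[Si](C)(C)Oc1ccc([Mg]Br)cc1 | intermediate
4 | trimethylsilyl enol ether of 5, E/Z mixture (not isolated) | CC(C)(C=CO[Si](C)(C)C)c1ccc(O[Si](C)(C)C(C)(C)C)cc1 | intermediate
5 | 3-[4-(tert-butyldimethylsilyloxy)phenyl]-3-methylbutanal | CC(C)(CC=O)c1ccc(O[Si](C)(C)C(C)(C)C)cc1 | intermediate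
6 | (2S)-2-bromo-3-[4-(tert-butyldimethylsilyloxy)phenyl]-3-methylbutanal | O=C[C@@H](Br)C(C)(C)c1ccc(O[Si](C)(C)C(C)(C)C)cc1 | intermediate
7 | allenylboronic acid pinacol ester | C=C=CB1OC(C)(C)C(C)(C)O1 | starting material
8 | pinacol borate ester of 9, O–B(pin) on C4 (not isolated) | C#CC[C@@H](OB1OC(C)(C)C(C)(C)O1)[C@@H](Br)C(C)(C)c1ccc(O[Si](C)(C)C(C)(C)C)cc1 | intermediate
9 | (4R,5S)-5-bromo-6-[4-(tert-butyldimethylsilyloxy)phenyl]-6-methylhept-1-yn-4-ol | C#CC[C@@H](O)[C@@H](Br)C(C)(C)c1ccc(O[Si](C)(C)C(C)(C)C)cc1 | intermediate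
10 | tert-butyl{4-[(3S,4R)-3-bromo-4-(tert-butyldimethylsilyloxy)-2-methylhept-6-yn-2-yl]phenoxy}dimethylsilane | C#CC[C@@H](O[Si](C)(C)C(C)(C)C)[C@@H](Br)C(C)(C)c1ccc(O[Si](C)(C)C(C)(C)C)cc1 | intermediate
11 | 4-[(3S,4R)-3-bromo-4-(tert-butyldimethylsilyloxy)-2-methylhept-6-yn-2-yl]phenol | C#CC[C@@H](O[Si](C)(C)C(C)(C)C)[C@@H](Br)C(C)(C)c1ccc(O)cc1 | intermediate
12 | (8S,9R)-8-bromo-9-(tert-butyldimethylsilyloxy)-7,7-dimethyl-11-methylidenespiro[5.5]undeca-1,4-dien-3-one | C=C1C[C@@H](O[Si](C)(C)C(C)(C)C)[C@@H](Br)C(C)(C)C12C=CC(=O)C=C2 | intermediate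
13 | (8S,9R)-8-bromo-9-hydroxy-7,7-dimethyl-11-methylidenespiro[5.5]undeca-1,4-dien-3-one (not isolated) | C=C1C[C@@H](O)[C@@H](Br)C(C)(C)C12C=CC(=O)C=C2 | intermediate
14 | (1S,6S,8S,9R)-8-bromo-1,9-epoxy-7,7-dimethyl-11-methylidenespiro[5.5]undec-4-en-3-one (oxygen bridges C9 and C1; C1 configuration as expected, erased in step 9) | C=C1C[C@H]2O[C@H]3CC(=O)C=C[C@@]13C(C)(C)[C@@H]2Br | intermediate
15 | (1S,6S,8S,9R)-8-bromo-1,9-epoxy-7,7-dimethyl-11-methylidenespiro[5.5]undecan-3-one | C=C1C[C@H]2O[C@H]3CC(=O)CC[C@@]13C(C)(C)[C@@H]2Br | intermediate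
16 | C2=C3 tert-butyldimethylsilyl enol ether of 15 (not isolated) | C=C1C[C@H]2O[C@H]3C=C(O[Si](C)(C)C(C)(C)C)CC[C@@]13C(C)(C)[C@@H]2Br | intermediate
17 | (6S,8S,9R)-8-bromo-9-(tert-butyldimethylsilyloxy)-7,7-dimethyl-11-methylidenespiro[5.5]undec-1-en-3-one | C=C1C[C@@H](O[Si](C)(C)C(C)(C)C)[C@@H](Br)C(C)(C)[C@@]12C=CC(=O)CC2 | intermediate
18 | (1R,6S,8S,9R)-8-bromo-9-(tert-butyldimethylsilyloxy)-7,7-dimethyl-11-methylidene-1-(phenylselanyl)spiro[5.5]undecan-3-one | C=C1C[C@@H](O[Si](C)(C)C(C)(C)C)[C@@H](Br)C(C)(C)[C@@]12[C@H]([Se]c3ccccc3)CC(=O)CC2 | intermediate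
19 | (1R,3R,6S,8S,9R)-8-bromo-9-(tert-butyldimethylsilyloxy)-3-(dibromomethyl)-7,7-dimethyl-11-methylidene-1-(phenylselanyl)spiro[5.5]undecan-3-ol | C=C1C[C@@H](O[Si](C)(C)C(C)(C)C)[C@@H](Br)C(C)(C)[C@@]12[C@H]([Se]c3ccccc3)C[C@@](O)(C(Br)Br)CC2 | intermediate
20 | Se-oxide of 19 (not isolated) | C=C1C[C@@H](O[Si](C)(C)C(C)(C)C)[C@@H](Br)C(C)(C)[C@@]12[C@H]([Se](=O)c3ccccc3)C[C@@](O)(C(Br)Br)CC2 | intermediate
21 | (3R,6S,8S,9R)-8-bromo-9-(tert-butyldimethylsilyloxy)-3-(dibromomethyl)-7,7-dimethyl-11-methylidenespiro[5.5]undec-1-en-3-ol | C=C1C[C@@H](O[Si](C)(C)C(C)(C)C)[C@@H](Br)C(C)(C)[C@@]12C=C[C@@](O)(C(Br)Br)CC2 | intermediate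
22 | Mailiohydrin, (3R,6S,8S,9R)-8-bromo-3-(dibromomethyl)-7,7-dimethyl-11-methylidenespiro[5.5]undec-1-ene-3,9-diol | C=C1C[C@@H](O)[C@@H](Br)C(C)(C)[C@@]12C=C[C@@](O)(C(Br)Br)CC2 | target

## Step count and risks

Total steps: 13. Longest linear sequence: 13 steps (1 or 2 → 22).

Steps most likely to fail:

1. Step 6. The gold-activated alkyne may be consumed by hydration or by participation of the C4 silyl ether oxygen faster than the hindered ipso carbon attacks, or the spirodienone may undergo an acid-induced dienone–phenol 1,2-shift. The fallback uses an electrophile-triggered ring closure instead of π-acid catalysis. It sets out from 10: iodonium-induced ipso-cyclisation of the aryl silyl ether (ICl, CH2Cl2, −78 °C, the silyl group being lost as the dienone forms) should give (8S,9R,11E)-8-bromo-9-(tert-butyldimethylsilyloxy)-11-(iodomethylidene)-7,7-dimethylspiro[5.5]undeca-1,4-dien-3-one F1. Palladium-catalysed hydrodeiodination (Pd(OAc)2, PPh3, HCO2H, Et3N, aq NaHCO3 work-up) should then rejoin the route at 12.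

2. Step 7. Ring A must leave its chair for a boat before the hydroxyl can reach the enone, so the conjugate addition may be slow or lie on the open side, and base may instead induce ring contraction of the cis-bromohydrin. The fallback uses reagent control instead of a substrate tether. It sets out from 12: a chiral copper hydride conjugate reduction (Cu(OAc)2, one enantiomer of DTBM-SEGPHOS chosen by screening, PMHS, t-BuOH, toluene) should differentiate the two diastereotopic enone arms and reduce C4=C5 directly. It comes back to the route at 17 and makes no new compound (F0).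

3. Step 11. The basic carbenoid may expel phenylselenolate (retro-Michael) before it adds, or attack may leak to the axial face; either erodes the C3 configuration. The fallback uses an epoxide instead of the selenide as mask and control element. It sets out from 17: nucleophilic epoxidation (t-BuOOH, DBU, CH2Cl2) should give the 1,2-epoxide of 17 with the oxirane oxygen on the ring-B face opposite to the axial C11, F2. Dibromomethyllithium (CH2Br2, LDA, THF, −90 °C, AcOH quench) should add anti to the oxirane oxygen to give the corresponding epoxy dibromomethyl carbinol F3. Rhenium-catalysed oxygen transfer to phosphine (MeReO3 cat., PPh3, benzene) should deoxygenate the oxirane to the C1=C2 alkene and rejoin the route at 21.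

Further compounds
F1 | step 6 | (8S,9R,11E)-8-bromo-9-(tert-butyldimethylsilyloxy)-11-(iodomethylidene)-7,7-dimethylspiro[5.5]undeca-1,4-dien-3-one | I/C=C1\C[C@@H](O[Si](C)(C)C(C)(C)C)[C@@H](Br)C(C)(C)C12C=CC(=O)C=C2
F0 | step 7 | none | none
F2 | step 11 | 1,2-epoxide of 17, oxirane oxygen on the ring-B face opposite to C11 | C=C1C[C@@H](O[Si](C)(C)C(C)(C)C)[C@@H](Br)C(C)(C)[C@@]12[C@@H]3O[C@@H]3C(=O)CC2
F3 | step 11 | 3-(dibromomethyl) carbinol from F2, hydroxyl cis to the oxirane oxygen, (3R) as in the target | C=C1C[C@@H](O[Si](C)(C)C(C)(C)C)[C@@H](Br)C(C)(C)[C@@]12[C@@H]3O[C@@H]3[C@@](O)(C(Br)Br)CC2
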